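Its constants are invented.

Reckon this flask through one ratio of two capture constants rather than stepping the whole run.

    starting material + free enzyme ⇌ first complex (K1 = 9.3 M⁻¹, k1 = 21 M⁻¹ s⁻¹)
    first complex → loaded enzyme + first product (k2 = 3.1 s⁻¹)
    second substrate + loaded enzyme ⇌ second complex (K3 = 8.8 M⁻¹, k3 = 15 M⁻¹ s⁻¹)
    second complex → free enzyme + target (k4 = 0.24 s⁻¹)
    2 second substrate → homo dimer (k5 = 1.2 × 10⁻⁴ M⁻¹ s⁻¹)
    solid substrate ⇌ starting material, rate k6*(cs6 - [starting material]) while solid is left; crystals form when [starting material] > cs6 (cs6 = 39 mM, k6 = 2.4 × 10⁻⁵ s⁻¹)

solid substrate 0.10 M; second substrate 1.05 equiv; free enzyme 0.01 mol%

1. the form that holds most of the catalyst when 5.0% of the solid substrate are converted (what has only dissolved counts as not reacted) (first complex / loaded enzyme / free enzyme / second complex)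
2. its share of the catalyst then
3. apparent order in second substrate when 5.0% of the solid substrate are converted (what has only dissolved counts as not reacted) (percent change of the rate of making target for one percent more second substrate charged)
4. factor on the rate of making target when 5.0% of the solid substrate are converted (what has only dissolved counts as not reacted) if second substrate is charged twice over

A capture constant is the binding rate constant times the fraction of complexes that go on instead of falling back. Free enzyme capturing starting material over loaded enzyme capturing second substrate gives 6.56, the capture ratio. In a steady cycle each form's share is its wait per turn, so loaded enzyme over free enzyme equals this ratio times starting material over second substrate.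

My reckoning for 0.179 d: dissolution slackens as starting material builds, and taking the mean level midway between nothing and the final one leaves 8.00% of the solid charge dissolved and unreacted. Dimerisation and the conversion leave 67.2% of the second substrate charge. Loaded over free is then 0.744. Adding the two complexes gives free enzyme 45.9% and loaded enzyme 34.1%. With starting material held, the order in present second substrate equals that loaded share; the hand reckoning stops there.

The forecast has free enzyme at 47% (43% to 51%), more than this reckoning's free enzyme, with order 0.17, factor 1.09 and the words “Free enzyme therefore dominates”.

The flask gives free enzyme at 46.8%, order 0.19 and factor 1.10. Loaded enzyme holds 33.4%, a reading of 0.713 for loaded over free, and the order, taken on the charge, stands lower than the reckoned loaded share. At 1.00 d this flask has starting material at 21.5% of the solid charge and second substrate at 16.4% of its own, so the capture ratio predicts loaded over free of 8.18. The resting state of this flask has moved to loaded enzyme, at 79.0% against free enzyme's 9.66%, a ratio of 8.18.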